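# Proposed total synthesis of CNP0258231.4 by palladium 1,4-oxylactonisation with stereochemical relay from C1

## Analysis of the target

The target is a bisabolane-type triester in which a cyclohexane ring (C1–C6) carries at C1 the chain C7(=C14H2)–C8H(O-angelate)–C9H2–C10H–C11(CH3)2, with C10–C11 closed as a trisubstituted epoxide. C2 and C3 carry two further angelates, C4 carries a methyl group (C15) and shares a second trisubstituted epoxide with C5, and C6 is the only ring methylene. Of the seven stereocentres, C1–C5 are contiguous, with the C1 chain, O2, O3 and the C4–C5 epoxide oxygen all on one ring face (called α here; the C4 methyl is β), which is (1R,2S,3S,4R,5R) in these locants, whereas C8 (S) and C10 (R) are insulated from the ring and from each other and need reagent control. The sensitive groups are the two acid-labile epoxides, the three (Z)-2-methylbut-2-enoates (prone to Z→E isomerisation and to migration between the cis-vicinal O2 and O3) and the 1,1-disubstituted alkene allylic to the C8 ester. The difficulty lies in the all-cis, fully substituted C1–C5 array, which thermodynamic control cannot deliver, together with the late triple acylation of hindered hydroxyls beside two epoxides. The structural feature exploited is that O2 and O5 are 1,4-related across C3–C4 and both cis to the C1 chain, which is the pattern left when a C2=C3–C4=C5 diene is oxidised at both termini, at C2 by a carboxylate tethered to C1 and at C5 by an external oxygen nucleophile on the same face. The C3=C4 alkene that remains can carry oxygen from C5 to C3 and then host the epoxide, and the carboxyl carbon of the tether becomes C14, the handle for C8.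

## Retrosynthetic reasoning

**32 ⇒ 31.** The C10–C11 epoxide is cut first. Its alkene is the only electron-rich trisubstituted one in 31, so a catalyst-controlled oxygen transfer can be chemoselective, and the labile side-chain epoxide is not carried through the synthesis.

**31 ⇒ 28 + 29.** The three ester C–O bonds are cut together, so that triol 28 takes up three molecules of acid 29, each delivered as the mixed anhydride 30. Doing this in one operation after all base- and fluoride-mediated steps avoids acyl migration between O2 and O3 and avoids carrying angelates through reductions.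

**28 ⇒ 27 ⇒ 26 ⇒ 25 ⇒ 24.** The C8 carbinol beside the C7=C14 methylene is the signature of a reductively opened 7,8-epoxy-14-iodide (26). The epoxide 25 comes from asymmetric epoxidation of the primary allylic alcohol 24, so C8 is set by reagent control and C14 ends as the methylene. Desilylation of 27 then gives 28.

**24 ⇒ 23 ⇒ 22 ⇒ 21.** The allylic alcohol 24 is traced through diol 22 to the α-alkylidene lactone 21, whose carbonyl is C14 and whose ring oxygen is O2. Because O2 and C14 are 1,4-related, O2 would close a five-membered cyclic ether as soon as C14 bears a leaving group. Diol 22 is therefore bis-silylated (23) and the primary ether released selectively (24).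

**21 ⇒ 19 ⇒ 16 + 18; 18 ⇒ 17.** The C7=C8 bond is cut by aldol addition and dehydration (through mesylate 20) between the enolate of lactone 16 and aldehyde 18, which brings C8–C13 in one piece; 18 is the oxidation product of alcohol 17. The C10=C11 alkene is kept as such until the last step.

**16 ⇒ 15 ⇒ 14.** The C4–C5 epoxide is cut back to the allylic alcohol 14. O3 is α, so a hydroxyl-directed epoxidation puts the epoxide on the α face. Silylation then protects O3 for the enolate chemistry.

**14 ⇒ 12 ⇒ 11 ⇒ 10 ⇒ 9.** The C3 carbinol with C4=C5 is the Wharton transposition product of epoxy ketone 12 (through hydrazone 13). Compound 12 comes from the 5α-alcohol 10 by O5-directed epoxidation of C3=C4 (11) and oxidation. The C3–O bond made in the directed epoxidation is the one kept, so the α configuration passes from C5 to C3.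

**9 ⇒ 7 + 8 (key disconnection).** The C2–O and C5–O bonds are cut together. Forward, a palladium-catalysed 1,4-oxylactonisation of diene acid 7 with the acetate of 8 must close the γ-lactone cis on C1–C2 and place the acetate at C5 on the same face. One stereocentre thereby controls two new ones and leaves the alkene where the next steps need it.

**7 ⇒ 6 ⇒ 5 ⇒ 4.** The diene is made from enone 4 through the cross-conjugated dienyl triflate 5 and a methyl cross-coupling to 6, then ester hydrolysis. This fixes both double bonds and the methyl position unambiguously, which a halogenation–elimination sequence on a ring with a single alkene would not.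

**4 ⇒ 3 ⇒ 1 + 2.** The enone ring is opened by retro-aldol condensation to keto aldehyde 3. Its single stereocentre (the future C1) comes from an organocatalytic Michael addition of aldehyde 1 to enone 2.

## Alternatives that were turned down

**Alternative 1:** The C8–O bond and the C7=C14 methylene are traced to a 7,8-epoxide whose third carbon is a C9 carbinol, so the side chain is grown from a fully oxygenated ring.
- Forward key step: the (E)-allylic alcohol A1 (C9 hydroxymethyl; C7 bearing a methyl group and the ring) is epoxidised with Ti(OiPr)4, L-(+)-diethyl tartrate and tBuOOH to the (7S,8S)-epoxy alcohol A2. The epoxide is then opened toward the C14 methyl to give the C8 carbinol, and C9 is used to attach C10–C13.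
- For: C8 is set by reagent control on a standard substrate class. It is stronger than the chosen route on one point: O2 never competes with the carbinol carbon, so the two steps spent masking O2 are not needed.
- Against: A1 presupposes all five ring stereocentres, the harder half of the problem. The epoxide-to-allylic-alcohol isomerisation must remove a C14 hydrogen and not H1, and must distinguish the side-chain epoxide from the ring epoxide of the same substitution type. C9 still has to be turned into the C9–C10 bond.
- Comparison: on C8 the two are equal, since the chosen route uses the same asymmetric epoxidation (on C7=C8 with the carbinol at C14). The chosen route replaces the isomerisation by a regiochemically unambiguous reductive opening and also supplies the ring.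

**Alternative 2:** C1–C6 and C4–C5 are cut in a [4+2] cycloaddition. 6-Methyl-2-pyrone A3 supplies C1–C4, the oxygen on C4 and the carbonyl carbon C7; enone 2 supplies C5–C6, with its acetyl group on C5 as a masked oxygen.
- Forward key step: a chiral oxazaborolidinium Lewis acid (the triflimide salt of an N-protonated B-aryl oxazaborolidine derived from diphenylprolinol) is to give the endo bicyclic lactone A4.
- For: one step builds the carbocycle and locks C7 and O4 cis through the lactone bridge. The endo acetyl is anti to the bridge, so after Baeyer–Villiger oxidation O5 is set up for an invertive closure of the α-epoxide by O4, and the C2=C3 alkene is open on the bridge side for cis-dihydroxylation. In ring-forming economy and convergence this is stronger than the chosen route, which needs five steps before its key step.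
- Against: simple 2-pyrones are sluggish, electron-poor dienes toward enones, and their adducts tend to undergo decarboxylative cycloreversion on heating. Enantiocontrol by a Lewis acid that can bind either partner is uncertain. Afterwards C7 is a carboxyl carbon that must become a 1,1-disubstituted alkene beside a new C8 stereocentre, the bridged lactone must be opened against its tendency to re-close, and five oxygens must be differentiated.
- Comparison: the chosen strategy offers instead ring centres relayed from C1 by tether- and hydroxyl-directed steps of predictable outcome, and a carbonyl (C14) exactly where the handle for C8 is wanted.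

**Alternative 3:** The C1–C2 ring bond and the lactone C8–O2 bond are cut, leading to the acyclic aldehyde–allylic bromide A5.
- Forward key step: CrCl2 (divalent chromium) converts the bromide of A5 into an allylchromium that adds through C1 to the C2 aldehyde. The alkoxide then lactonises onto the C8 ester to give the cis-fused α-methylene lactone A6 (C7=C14 in place, lactone carbonyl = C8, O3 silyl ether, C4=C5).
- For: C14 and C8 arrive at the correct oxidation level, so the epoxide–iodide transposition and its protecting-group work are not needed. Here it is stronger than the chosen route. O3 and C4=C5 are set for the same directed epoxidation.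
- Against: A5 is a long, fragile linear precursor with a Z-trisubstituted alkene, an epimerisable α-silyloxy aldehyde and an allylic bromide. The C1/C2 configuration relative to C3 rests on the facial preference of an α-alkoxy aldehyde in the ring closure, which must give cis O2/O3 and is not assured. A6 is a reactive Michael acceptor, so acyl addition at C8 competes with conjugate addition, and C8 then needs a reagent-controlled reduction.
- Comparison: the chosen route is longer after its key step, but its precursor 7 has one stereocentre and is reached in five steps, and every ring centre is relayed intramolecularly.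

Key step: step 6

## Route

Remark (assumption): in step 1 the sense of induction is taken from the usual steric-shielding model of diarylprolinol ether enamines. Locants and α/β are those fixed in the analysis; in lactones 9–21 the carbonyl carbon is C14 and the α-carbon is C7.

Step 1
Reactants: 1 methyl 4-oxobutanoate; 2 methyl vinyl ketone
Product: 3 methyl (3R)-3-formyl-6-oxoheptanoate
Conditions: (R)-2-(methoxydiphenylmethyl)pyrrolidine (5 mol %), ethyl 3,4-dihydroxybenzoate (20 mol %), neat, 4 °C
Reagents that add atoms: none
Why: Organocatalytic asymmetric Michael addition through the (E)-enamine of 1; the diphenylmethyl ether group of the (R)-catalyst blocks one enamine face, so 2 adds to the other and sets the future C1 as (R), while the catechol ester activates the enone by hydrogen bonding.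

Step 2
Reactants: 3 methyl (3R)-3-formyl-6-oxoheptanoate
Product: 4 methyl 2-[(1R)-4-oxocyclohex-2-en-1-yl]acetate
Conditions: p-TsOH·H2O (10 mol %), toluene, 80 °C, Dean–Stark
Reagents that add atoms: none
Why: Acid-catalysed intramolecular aldol condensation; only the methyl ketone enol reaches the aldehyde through a six-membered transition state, and dehydration gives the conjugated enone with the stereocentre now at the γ position, which is not enolised under these non-basic conditions.

Step 3
Reactants: 4 methyl 2-[(1R)-4-oxocyclohex-2-en-1-yl]acetate
Product: 5 methyl 2-[(1R)-4-(trifluoromethylsulfonyloxy)cyclohexa-2,4-dien-1-yl]acetate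
Conditions: LiN(SiMe3)2, THF, −78 °C; PhNTf2, −78 → 0 °C
Reagents that add atoms: N-phenylbis(trifluoromethanesulfonimide), O=S(=O)(N(c1ccccc1)S(=O)(=O)C(F)(F)F)C(F)(F)F
Why: Kinetic deprotonation of a cyclohex-2-enone at the α′ carbon (C5) gives the cross-conjugated dienolate, which is O-sulfonylated to the 2-triflyloxy-1,3-diene; the γ hydrogen on C1 and the less acidic ester α-hydrogens are not removed at −78 °C, so the stereocentre is kept.

Step 4
Reactants: 5 methyl 2-[(1R)-4-(trifluoromethylsulfonyloxy)cyclohexa-2,4-dien-1-yl]acetate
Product: 6 methyl 2-[(1R)-4-methylcyclohexa-2,4-dien-1-yl]acetate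
Conditions: MeZnCl, Pd(PPh3)4 (5 mol %), THF, 25 °C
Reagents that add atoms: methylzinc chloride, C[Zn]Cl
Why: Negishi cross-coupling of an alkenyl triflate; oxidative addition to Pd(PPh3)4 (zerovalent palladium), transmetallation and reductive elimination retain the alkene position and tolerate the ester, placing the methyl group on C4 of the diene.

Step 5
Reactants: 6 methyl 2-[(1R)-4-methylcyclohexa-2,4-dien-1-yl]acetate
Product: 7 (R)-2-(4-methylcyclohexa-2,4-dien-1-yl)acetic acid
Conditions: LiOH, THF/H2O (3:1), 0 °C → rt; then aq. HCl to pH 3 at 0 °C; used at once under argon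
Reagents that add atoms: lithium hydroxide, [Li+].[OH-]
Why: Saponification of a methyl ester; C1 is not acidic and the diene is stable to cold aqueous base, and immediate use avoids air oxidation of the 1,3-cyclohexadiene.

Step 6
Reactants: 7 (R)-2-(4-methylcyclohexa-2,4-dien-1-yl)acetic acid; 8 acetic acid
Product: 9 (3aR,5R,7aS)-6-methyl-2-oxo-2,3,3a,4,5,7a-hexahydro-1-benzofuran-5-yl acetate (cis-fused C1–C2 γ-lactone with 5α-acetoxy group and C3=C4 alkene)
Conditions: Pd(OAc)2 (5 mol %), p-benzoquinone (2 equiv), LiOAc (2 equiv), LiCl (0.2 equiv), acetone/AcOH (4:1; AcOH is 8), 20 °C, slow addition of 7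
Reagents that add atoms: none
Why: This is a palladium-catalysed, quinone-driven 1,4-dioxygenation of a conjugated diene with an internal carboxylate (intramolecular 1,4-oxylactonisation), a known reaction type for cyclohexa-2,4-dienylacetic acids. Pd(OAc)2 (divalent palladium) binds the diene of 7 on the β face, away from the C1 substituent, and the tethered carboxylate adds to C2 anti to the metal in a 5-exo-trig closure that forms the γ-lactone (ring atoms O, C14, C7, C1, C2); cis fusion is enforced because the two-atom tether reaches C2 only from the α face. This leaves an η3-allyl palladium over C3–C4–C5 on the β face. With chloride on the metal, acetate cannot migrate from palladium and attacks from solution anti to it at C5, so O5 also ends on the α face; the new C2 and C5 stereocentres are thus both fixed by C1 through the tether and the anti/anti sequence. Attack at C5 rather than C3 is required and is secured by the steric and inductive shielding of C3 by the adjacent lactone oxygen. Benzoquinone reoxidises zerovalent palladium. The step also needs the oxidation to outrun cycloaddition of 7 with the quinone and dehydrogenation to an arene, hence slow addition of 7 at 20 °C.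

Step 7
Reactants: 9 cis-fused 5α-acetoxy lactone
Product: 10 (3aR,5R,7aS)-5-hydroxy-6-methyl-3a,4,5,7a-tetrahydro-1-benzofuran-2(3H)-one (5α-hydroxy lactone)
Conditions: K2CO3 (0.2 equiv), MeOH, 0 °C; neutralise with Amberlyst-15
Reagents that add atoms: none
Why: Base-catalysed transesterification removes the secondary acetate; the cis-fused γ-lactone is favoured over its ring-opened hydroxy ester and any opened material re-closes on neutralisation.

Step 8
Reactants: 10 5α-hydroxy lactone
Product: 11 3α,4α-epoxy-5α-hydroxy lactone
Conditions: VO(acac)2 (3 mol %), tBuOOH (1.5 equiv), CH2Cl2, 0 °C → rt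
Reagents that add atoms: tert-butyl hydroperoxide, CC(C)(C)OO
Why: Hydroxyl-directed epoxidation; the C5 alkoxide binds vanadium and delivers the peroxide oxygen intramolecularly to the α face of C3=C4, setting C3 and C4 cis to O5 even though this is the face of the lactone ring.

Step 9
Reactants: 11 3α,4α-epoxy-5α-hydroxy lactone
Product: 12 3α,4α-epoxy-5-oxo lactone
Conditions: Dess–Martin periodinane, NaHCO3, CH2Cl2, 0 °C → rt
Reagents that add atoms: none
Why: Dess–Martin oxidation of a secondary alcohol under buffered, non-acidic conditions that leave the epoxide and the lactone untouched.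

Step 10
Reactants: 12 3α,4α-epoxy-5-oxo lactone
Product: 14 (3aR,7R,7aS)-7-hydroxy-6-methyl-3a,4,7,7a-tetrahydro-1-benzofuran-2(3H)-one (3α-hydroxy lactone with C4=C5), via epoxy hydrazone 13 (not isolated)
Conditions: N2H4·H2O (3 equiv), AcOH (0.3 equiv), MeOH, 0 °C → rt
Reagents that add atoms: none
Why: Wharton transposition; hydrazone 13 opens the epoxide to a vinyl diazene that loses N2, placing the alkene at C4=C5 while the C3–O bond, and with it the α configuration at C3, is untouched; hydrazone formation at the ketone is much faster than attack on the lactone at 0 °C.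

Step 11
Reactants: 14 3α-hydroxy lactone with C4=C5
Product: 15 3α-hydroxy-4α,5α-epoxy lactone
Conditions: VO(acac)2 (3 mol %), tBuOOH (1.5 equiv), CH2Cl2, 0 °C → rt
Reagents that add atoms: tert-butyl hydroperoxide, CC(C)(C)OO
Why: Second hydroxyl-directed vanadium epoxidation, now from O3 to the α face of C4=C5; it sets C4 and C5 and completes the all-cis ring array.

Step 12
Reactants: 15 3α-hydroxy-4α,5α-epoxy lactone
Product: 16 3α-(tert-butyldimethylsilyloxy)-4α,5α-epoxy lactone
Conditions: tBuMe2SiOTf, 2,6-lutidine, CH2Cl2, −78 → 0 °C
Reagents that add atoms: tert-butyldimethylsilyl trifluoromethanesulfonate, CC(C)(C)[Si](C)(C)OS(=O)(=O)C(F)(F)F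
Why: Silylation of the hindered C3 alcohol with the silyl triflate and a hindered base; the cis epoxy alcohol cannot undergo epoxide migration because O3 is syn to the C4–O bond.

Step 13
Reactants: 17 4-methylpent-3-en-1-ol
Product: 18 4-methylpent-3-enal
Conditions: Dess–Martin periodinane, NaHCO3, CH2Cl2, 0 °C; filtered and used at once as a solution
Reagents that add atoms: none
Why: Buffered Dess–Martin oxidation of a primary homoallylic alcohol; neutral conditions and immediate use avoid migration of the β,γ double bond into conjugation.

Step 14
Reactants: 16 3α-silyloxy-4α,5α-epoxy lactone; 18 4-methylpent-3-enal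
Product: 19 C7-(1-hydroxy-4-methylpent-3-enyl) lactone (aldol adduct; mixture at C7 and C8)
Conditions: LiN(iPr)2, THF, −78 °C; 18, −78 °C; AcOH quench at −78 °C
Reagents that add atoms: none
Why: Aldol addition of the lithium lactone enolate (C7) to the aldehyde forms the C7–C8 bond; the two new centres are not controlled and need not be, since C7 becomes trigonal and C8 is reset later.

Step 15
Reactants: 19 aldol adduct
Product: 21 (E)-α-alkylidene lactone (C7=C8; C9 anti to the C14 carbonyl), via C8 mesylate 20 (not isolated)
Conditions: MsCl, Et3N, CH2Cl2, 0 °C; then DBU, 0 °C → rt (short)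
Reagents that add atoms: none
Why: Mesylation and base-induced elimination through the lactone enolate (E1cB) give the conjugated α-alkylidene lactone; the (E) isomer is the thermodynamically preferred product of this stereoconvergent elimination and is purified here.

Step 16
Reactants: 21 (E)-α-alkylidene lactone
Product: 22 (E)-allylic diol (C14–OH and 2α-OH free; 3α-silyloxy; 4α,5α-epoxide; C10=C11)
Conditions: iBu2AlH (4 equiv), CH2Cl2, −78 → −20 °C; aq. potassium sodium tartrate
Reagents that add atoms: none
Why: 1,2-Reduction of the unsaturated lactone by excess iBu2AlH through the lactol to the diol; the low temperature keeps the epoxide and silyl ether intact and the alkene geometry is retained.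

Step 17
Reactants: 22 (E)-allylic diol
Product: 23 bis(triethylsilyl) ether of 22 (O14 and O2)
Conditions: Et3SiOTf, 2,6-lutidine, CH2Cl2, −78 °C
Reagents that add atoms: triethylsilyl trifluoromethanesulfonate, CC[Si](CC)(CC)OS(=O)(=O)C(F)(F)F
Why: Exhaustive silylation; O2 must be blocked because it lies 1,4 to C14 and would close a five-membered cyclic ether once C14 carries a leaving group.

Step 18
Reactants: 23 bis(triethylsilyl) ether
Product: 24 (E)-allylic alcohol with free C14–OH (2α-triethylsilyloxy and 3α-tert-butyldimethylsilyloxy retained)
Conditions: PPTS (10 mol %), MeOH/CH2Cl2 (1:4), −10 °C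
Reagents that add atoms: none
Why: Acid-catalysed methanolysis distinguishes silyl ethers by steric access; the primary allylic triethylsilyl ether is cleaved far faster than the two hindered secondary silyl ethers, and the mild acid at −10 °C spares the epoxide.

Step 19
Reactants: 24 (E)-allylic alcohol
Product: 25 (7S,8S)-7,8-epoxy-14-ol
Conditions: Ti(OiPr)4 (20 mol %), L-(+)-diethyl tartrate (24 mol %), tBuOOH (2 equiv), 4 Å molecular sieves, CH2Cl2, −25 °C
Reagents that add atoms: tert-butyl hydroperoxide, CC(C)(C)OO
Why: Sharpless asymmetric epoxidation of a primary (E)-allylic alcohol; by the established facial rule the L-(+)-tartrate complex delivers oxygen to the face that gives (7S,8S), so C8 is set by the reagent, and the isolated C10=C11 alkene is inert to this system.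

Step 20
Reactants: 25 (7S,8S)-7,8-epoxy-14-ol
Product: 26 7,8-epoxy-14-iodide (7R,8S by descriptor; same spatial arrangement as 25)
Conditions: PPh3, I2, imidazole, CH2Cl2, 0 °C → rt
Reagents that add atoms: iodine, II
Why: Appel-type iodination of the primary alcohol through its alkoxyphosphonium ion; O2 and O3 are silylated, so no intramolecular ether formation can compete.

Step 21
Reactants: 26 7,8-epoxy-14-iodide
Product: 27 (8S)-allylic alcohol (C7=C14H2; C8–OH; silyl ethers at O2 and O3; 4α,5α-epoxide; C10=C11)
Conditions: Zn dust (activated), EtOH, 60 °C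
Reagents that add atoms: none
Why: Reductive elimination of a β-iodo epoxide; zinc inserts into the C14–I bond and the C7–O bond is expelled, giving the C7=C14 methylene and the C8 alkoxide without breaking the C8–O bond, so C8 stays (S).

Step 22
Reactants: 27 (8S)-allylic alcohol
Product: 28 2α,3α,8-triol ((8S); 4α,5α-epoxide; C7=C14; C10=C11)
Conditions: Bu4NF, THF, 0 °C → rt
Reagents that add atoms: none
Why: Fluoride-induced cleavage of both silyl ethers; no ester is present yet, so basic fluoride cannot cause acyl migration.

Step 23
Reactants: 28 2α,3α,8-triol; 29 angelic acid ((Z)-2-methylbut-2-enoic acid)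
Product: 31 tris-angelate with C10=C11 alkene, via mixed anhydride 30 (not isolated)
Conditions: 29 (6 equiv), 2,4,6-trichlorobenzoyl chloride (6 equiv), Et3N, toluene, rt, then filtration; 28, toluene, 75 °C
Reagents that add atoms: angelic acid (second and third molecule of 29), C/C=C(/C)C(=O)O.C/C=C(/C)C(=O)O
Why: Yamaguchi-type acylation in which three molecules of 29, each as its preformed mixed anhydride 30, are taken up, one on each of O8, O2 and O3, with loss of three molecules of water overall. No nucleophilic catalyst is used, so the angeloyl group is transferred without Z→E isomerisation; excess reagent and heat are used so that the hindered O2 and O3 are acylated as well as O8.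

Step 24
Reactants: 31 tris-angelate with C10=C11 alkene
Product: 32 CNP0258231.4 ((1R,2S,3S,4R,5R,8S,10R) in the locants used here)
Conditions: Shi ketone (1,2:4,5-di-O-isopropylidene-β-D-erythro-2,3-hexodiulo-2,6-pyranose, from D-fructose; 30 mol %), KHSO5 (as the triple salt 2KHSO5·KHSO4·K2SO4), K2CO3, Bu4NHSO4, MeCN/dimethoxymethane/aq. Na2B4O7 buffer (pH 10.5), 0 °C
Reagents that add atoms: potassium peroxymonosulfate, [K+].[O-]S(=O)(=O)OO
Why: Shi epoxidation; the chiral dioxirane reacts fastest with the electron-rich trisubstituted C10=C11 alkene and not with the conjugated angelates or the deactivated 1,1-disubstituted C7=C14 alkene, and by the spiro transition-state model the D-fructose-derived ketone gives the (10R) epoxide.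

## Compound list

1 | methyl 4-oxobutanoate | COC(=O)CCC=O | starting material
2 | methyl vinyl ketone (but-3-en-2-one) | CC(=O)C=C | starting material
3 | methyl (3R)-3-formyl-6-oxoheptanoate | COC(=O)C[C@H](C=O)CCC(C)=O | intermediate
4 | methyl 2-[(1R)-4-oxocyclohex-2-en-1-yl]acetate | COC(=O)C[C@@H]1C=CC(=O)CC1 | intermediate
5 | methyl 2-[(1R)-4-(trifluoromethylsulfonyloxy)cyclohexa-2,4-dien-1-yl]acetate | COC(=O)C[C@H]1CC=C(OS(=O)(=O)C(F)(F)F)C=C1 | intermediate
6 | methyl 2-[(1R)-4-methylcyclohexa-2,4-dien-1-yl]acetate | COC(=O)C[C@H]1CC=C(C)C=C1 | intermediate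
7 | (R)-2-(4-methylcyclohexa-2,4-dien-1-yl)acetic acid | OC(=O)C[C@H]1CC=C(C)C=C1 | intermediate
8 | acetic acid | CC(=O)O | starting material
9 | (3aR,5R,7aS)-6-methyl-2-oxo-2,3,3a,4,5,7a-hexahydro-1-benzofuran-5-yl acetate (cis-fused C1–C2 γ-lactone, 5α-acetoxy, C3=C4) | CC(=O)O[C@@H]1C[C@@H]2CC(=O)O[C@@H]2C=C1C | intermediate
10 | (3aR,5R,7aS)-5-hydroxy-6-methyl-3a,4,5,7a-tetrahydro-1-benzofuran-2(3H)-one (5α-hydroxy lactone) | O[C@@H]1C[C@@H]2CC(=O)O[C@@H]2C=C1C | intermediate
11 | 3α,4α-epoxy-5α-hydroxy lactone (epoxide of 10 on the hydroxyl face) | O[C@@H]1C[C@@H]2CC(=O)O[C@@H]2[C@@H]3O[C@]13C | intermediate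
12 | 3α,4α-epoxy-5-oxo lactone | O=C1C[C@@H]2CC(=O)O[C@@H]2[C@@H]3O[C@]13C | intermediate
13 | C5 hydrazone of 12 | NN=C1C[C@@H]2CC(=O)O[C@@H]2[C@@H]3O[C@]13C | intermediate
14 | (3aR,7R,7aS)-7-hydroxy-6-methyl-3a,4,7,7a-tetrahydro-1-benzofuran-2(3H)-one (3α-hydroxy lactone with C4=C5) | O[C@@H]1C(C)=CC[C@@H]2CC(=O)O[C@H]12 | intermediate
15 | 3α-hydroxy-4α,5α-epoxy lactone | O[C@@H]1[C@]3(C)O[C@@H]3C[C@@H]2CC(=O)O[C@H]12 | intermediate
16 | 3α-(tert-butyldimethylsilyloxy)-4α,5α-epoxy lactone | CC(C)(C)[Si](C)(C)O[C@@H]1[C@]3(C)O[C@@H]3C[C@@H]2CC(=O)O[C@H]12 | intermediate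
17 | 4-methylpent-3-en-1-ol | CC(C)=CCCO | starting material
18 | 4-methylpent-3-enal | CC(C)=CCC=O | intermediate
19 | aldol adduct: lactone 16 bearing a 1-hydroxy-4-methylpent-3-enyl group on C7 (mixture at C7 and C8) | CC(C)(C)[Si](C)(C)O[C@@H]1[C@]3(C)O[C@@H]3C[C@@H]2C(C(O)CC=C(C)C)C(=O)O[C@H]12 | intermediate
20 | C8 methanesulfonate of 19 | CC(C)(C)[Si](C)(C)O[C@@H]1[C@]3(C)O[C@@H]3C[C@@H]2C(C(OS(C)(=O)=O)CC=C(C)C)C(=O)O[C@H]12 | intermediate
21 | (E)-α-(4-methylpent-3-enylidene) lactone (C7=C8) | CC(C)(C)[Si](C)(C)O[C@@H]1[C@]3(C)O[C@@H]3C[C@@H]2/C(=C\CC=C(C)C)C(=O)O[C@H]12 | intermediate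
22 | (E)-allylic diol: C14–OH and 2α-OH free, 3α-silyloxy, 4α,5α-epoxide | CC(C)(C)[Si](C)(C)O[C@@H]1[C@]3(C)O[C@@H]3C[C@H](/C(CO)=C\CC=C(C)C)[C@@H]1O | intermediate
23 | O14,O2-bis(triethylsilyl) ether of 22 | CC(C)(C)[Si](C)(C)O[C@@H]1[C@]3(C)O[C@@H]3C[C@H](/C(CO[Si](CC)(CC)CC)=C\CC=C(C)C)[C@@H]1O[Si](CC)(CC)CC | intermediate
24 | (E)-allylic alcohol with free C14–OH, 2α-triethylsilyloxy and 3α-tert-butyldimethylsilyloxy groups | CC(C)(C)[Si](C)(C)O[C@@H]1[C@]3(C)O[C@@H]3C[C@H](/C(CO)=C\CC=C(C)C)[C@@H]1O[Si](CC)(CC)CC | intermediate
25 | (7S,8S)-7,8-epoxy-14-ol | CC(C)(C)[Si](C)(C)O[C@@H]1[C@]3(C)O[C@@H]3C[C@H]([C@@]4(CO)O[C@H]4CC=C(C)C)[C@@H]1O[Si](CC)(CC)CC | intermediate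
26 | 7,8-epoxy-14-iodide (7R,8S) | CC(C)(C)[Si](C)(C)O[C@@H]1[C@]3(C)O[C@@H]3C[C@H]([C@@]4(CI)O[C@H]4CC=C(C)C)[C@@H]1O[Si](CC)(CC)CC | intermediate
27 | (8S)-allylic alcohol: C7=C14H2, C8–OH, 2α-triethylsilyloxy, 3α-tert-butyldimethylsilyloxy, 4α,5α-epoxide | CC(C)(C)[Si](C)(C)O[C@@H]1[C@]3(C)O[C@@H]3C[C@H](C(=C)[C@@H](O)CC=C(C)C)[C@@H]1O[Si](CC)(CC)CC | intermediate
28 | 2α,3α,8-triol ((8S); 4α,5α-epoxide; C7=C14; C10=C11) | O[C@@H]1[C@]3(C)O[C@@H]3C[C@H](C(=C)[C@@H](O)CC=C(C)C)[C@@H]1O | intermediate
29 | angelic acid ((Z)-2-methylbut-2-enoic acid) | C/C=C(/C)C(=O)O | starting material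
30 | (Z)-2-methylbut-2-enoic 2,4,6-trichlorobenzoic anhydride | C/C=C(/C)C(=O)OC(=O)c1c(Cl)cc(Cl)cc1Cl | intermediate
31 | tris-angelate (O2, O3, O8) with C10=C11 alkene | C=C([C@H](CC=C(C)C)OC(=O)/C(C)=C\C)[C@H]1C[C@H]2O[C@@]2(C)[C@@H](OC(=O)/C(C)=C\C)[C@H]1OC(=O)/C(C)=C\C | intermediate
32 | CNP0258231.4 | C=C([C@H](C[C@H]1OC1(C)C)OC(=O)/C(C)=C\C)[C@H]1C[C@H]2O[C@@]2(C)[C@@H](OC(=O)/C(C)=C\C)[C@H]1OC(=O)/C(C)=C\C | target

## Step count and least certain steps

Total: 24 steps. Longest linear sequence: 23 steps (from 1 and 2 to 32 through steps 1–12 and 14–24); step 13 is a one-step branch.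

**Step 6 (key step).** The most likely failures are loss of cis control through inner-sphere acetate delivery, and consumption of the diene by cycloaddition with the quinone oxidant or by dehydrogenative aromatisation before the oxypalladation occurs. Fallback: from 7, iodolactonisation (I2, NaHCO3, MeCN/H2O, 0 °C) should add the carboxylate to C2 on the α face and iodine anti to it, giving the 3β-iodo lactone with C4=C5 F1. Displacement of this allylic iodide by Bu4NOAc in acetone with inversion places oxygen on the α face whichever terminus reacts. The anti-SN2′ course at C5 gives 9 directly. Direct SN2 at C3 gives the 3α-acetoxy lactone with C4=C5 F2, which on methanolysis (K2CO3, MeOH) is 14. The fallback therefore returns to the route at 9, or at 14 with steps 7–10 omitted.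

**Step 10.** Competing hydrazinolysis of the γ-lactone, or slow fragmentation of the hydrazone, may lower the return. Fallback: from 11, the C5 hydroxyl is converted with 1,1′-thiocarbonyldiimidazole into the O5-(imidazol-1-ylthiocarbonyl) derivative F3. Treatment with Bu3SnH and azobisisobutyronitrile in toluene at 80 °C generates the C5 radical, which opens the adjacent epoxide to an allyloxy radical that is reduced to 14 (radical deoxygenative epoxide fragmentation, Barton–McCombie type). The route is rejoined at 14.

**Step 15.** Base-induced migration of the new C7=C8 double bond toward C10=C11, through deprotonation at the doubly activated C9, and incomplete E selectivity are the main risks; proton transfer from the enolisable aldehyde in step 14 has the same origin. Fallback: from 16, deprotonation with LiN(iPr)2 (2.2 equiv) and trapping with ClP(O)(OEt)2, through the enol phosphate and its 1,3-phosphorus shift to carbon, gives the α-(diethoxyphosphoryl) lactone F4. Its weakly basic anion (KOtBu, THF, −78 → 0 °C) condenses with 18 in a Horner–Wadsworth–Emmons reaction to give 21 directly, without a β-mesyloxy intermediate or amidine base.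

**Step 21.** Lewis-acidic zinc salts may open the ring epoxide at 60 °C, and the preceding iodination at the neopentyl-like C14 may be slow. Fallback: from 25, Dess–Martin oxidation gives the 7,8-epoxy-14-aldehyde F5. N2H4·H2O with catalytic AcOH in MeOH at 0 °C then forms the hydrazone F6, which fragments in a Wharton transposition to 27. No substitution at C14 and no metal salt is involved.

**Step 23.** Incomplete acylation at the hindered O2 and O3, and Z→E isomerisation of the angeloyl group under forcing conditions, are the likely problems. Fallback: from 28, carbodiimide esterification (EDC, 4-dimethylaminopyridine) with 2-[bis(2,2,2-trifluoroethoxy)phosphoryl]propanoic acid gives the tris(phosphonopropanoate) F7. A threefold Still–Gennari olefination with acetaldehyde (KN(SiMe3)2, 18-crown-6, THF, −78 °C) then builds the three (Z)-2-methylbut-2-enoates in place and returns to 31.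

## Further compounds

F1 | step 6 | 3β-iodo cis-fused lactone with C4=C5 (iodolactone of 7) | I[C@H]1C(C)=CC[C@@H]2CC(=O)O[C@H]12
F2 | step 6 | 3α-acetoxy cis-fused lactone with C4=C5 (acetate of 14) | CC(=O)O[C@@H]1C(C)=CC[C@@H]2CC(=O)O[C@H]12
F3 | step 10 | O5-(imidazol-1-ylthiocarbonyl) derivative of 11 | S=C(n4ccnc4)O[C@@H]1C[C@@H]2CC(=O)O[C@@H]2[C@@H]3O[C@]13C
F4 | step 15 | C7-(diethoxyphosphoryl) derivative of lactone 16 | CC(C)(C)[Si](C)(C)O[C@@H]1[C@]3(C)O[C@@H]3C[C@@H]2C(P(=O)(OCC)OCC)C(=O)O[C@H]12
F5 | step 21 | 7,8-epoxy-14-aldehyde from 25 | CC(C)(C)[Si](C)(C)O[C@@H]1[C@]3(C)O[C@@H]3C[C@H]([C@@]4(C=O)O[C@H]4CC=C(C)C)[C@@H]1O[Si](CC)(CC)CC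
F6 | step 21 | hydrazone of F5 | CC(C)(C)[Si](C)(C)O[C@@H]1[C@]3(C)O[C@@H]3C[C@H]([C@@]4(C=NN)O[C@H]4CC=C(C)C)[C@@H]1O[Si](CC)(CC)CC
F7 | step 23 | O2,O3,O8-tris{2-[bis(2,2,2-trifluoroethoxy)phosphoryl]propanoate} of 28 | C=C([C@H](CC=C(C)C)OC(=O)C(C)P(=O)(OCC(F)(F)F)OCC(F)(F)F)[C@H]1C[C@H]2O[C@@]2(C)[C@@H](OC(=O)C(C)P(=O)(OCC(F)(F)F)OCC(F)(F)F)[C@H]1OC(=O)C(C)P(=O)(OCC(F)(F)F)OCC(F)(F)F
A1 | alternative 1 | (E)-allylic alcohol with C9 carbinol, C7 methyl and the bis-silylated epoxy ring | OC/C=C(\C)[C@H]1C[C@H]2O[C@@]2(C)[C@@H](O[Si](C)(C)C(C)(C)C)[C@H]1O[Si](C)(C)C(C)(C)C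
A2 | alternative 1 | (7S,8S)-7,8-epoxy-9-ol | OC[C@@H]1O[C@@]1(C)[C@H]1C[C@H]2O[C@@]2(C)[C@@H](O[Si](C)(C)C(C)(C)C)[C@H]1O[Si](C)(C)C(C)(C)C
A3 | alternative 2 | 6-methyl-2H-pyran-2-one | CC1=CC=CC(=O)O1
A4 | alternative 2 | endo-7-acetyl-1-methyl-2-oxabicyclo[2.2.2]oct-5-en-3-one | O=C1O[C@@]2(C)C=C[C@@H]1C[C@@H]2C(C)=O
A5 | alternative 3 | methyl (2Z,5Z,7R)-2-(bromomethyl)-7-(tert-butyldimethylsilyloxy)-6-methyl-8-oxoocta-2,5-dienoate (acyclic aldehyde–allylic bromide) | O=C[C@H](O[Si](C)(C)C(C)(C)C)/C(C)=C\C/C=C(\CBr)C(=O)OC
A6 | alternative 3 | cis-fused α-methylene-γ-butyrolactone on C1–C2 with C3 silyl ether and C4=C5 alkene | C=C1C(=O)O[C@@H]2[C@H](O[Si](C)(C)C(C)(C)C)C(C)=CC[C@H]12
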